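**Plan**
Numbering: C7/C7' benzylic CH2, C8/C8' methine, C9/C9' methyl. The target is the C2-symmetric (8R,8'R)-1,4-diaryl-2,3-dimethylbutane with two identical 3,4-dihydroxy-5-methoxyphenyl rings and no other ring.
Enabling feature: the only stereocentres, C8 and C8', are bonded to each other in an open chain and each carries a one-carbon arm. With C9 as CO2H and C7' as an alkene CH, the array O=C9–C8–C8'–C7'=C is a γ,δ-unsaturated acid, the retron of an ester-enolate [3,3] shift.
Cuts (retro): aryl C1'–C7' (aryl Grignard + aldehyde); the C7'=C alkene and the C9 oxidation level (CH3 ← CH2OTs ← CO2H); C8–C8' (Ireland–Claisen); the ester C–O bond; C7–C8 of the arylpropanoic acid (Meldrum's acid homologation).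
Forward: ring A aldehyde → C7–C8–C9 acid → ester of a five-carbon allylic alcohol → C8–C8' bond → C9 methyl → C7' aldehyde → ring B → global hydrogenolysis. No ring is formed at any stage.
Stereochemistry: one lipase-resolved S carbinol centre is relayed to C8' across the E-allyl unit. The E-ketene acetal/E-alkene pairing in a chair fixes C8 relative to C8'. The later C7' carbinol centre is erased.

Key step: step 5

Assumption: salts that differ from a listed compound only by a proton restored on work-up (carboxylates, alkoxides, phenoxides) and catalyst- or reagent-bound species (acyl-enzyme, O-acylisourea, osmate ester) are not numbered separately.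

**Step 1**
Reactants: 1 5-hydroxyvanillin (3,4-dihydroxy-5-methoxybenzaldehyde)
Product: 2 3,4-bis(benzyloxy)-5-methoxybenzaldehyde
Conditions: BnBr (2.4 equiv), K2CO3, DMF, 60 °C, N2
Reagents that add atoms: benzyl bromide, BrCc1ccccc1
Why: Williamson etherification of both phenols with the aldehyde inert; benzyl is chosen because it withstands LDA, hydrides, OsO4/NaIO4 and Grignard reagents and leaves in the closing hydrogenolysis.

**Step 2**
Reactants: 2 3,4-bis(benzyloxy)-5-methoxybenzaldehyde; 3 Meldrum's acid (2,2-dimethyl-1,3-dioxane-4,6-dione)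
Product: 7 3-[3,4-bis(benzyloxy)-5-methoxyphenyl]propanoic acid, via arylidene Meldrum's acid 4 (not isolated), via benzyl Meldrum's acid 5 (not isolated), via benzylmalonic acid 6 (not isolated)
Conditions: HCO2H–Et3N (5:2), 95–100 °C; then aq. HCl
Reagents that add atoms: water, O (released in the condensation, taken up again when the dioxanedione ring opens)
Why: This is the known one-pot conversion of ArCHO into ArCH2CH2CO2H (Knoevenagel condensation, conjugate hydride transfer from formate to the electrophilic alkylidene Meldrum's acid, then ring hydrolysis and decarboxylation), and with no hydrogenation metal present the benzyl ethers stay.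

**Step 3**
Reactants: 8 rac-(E)-pent-3-en-2-ol
Product: 9 (S,E)-pent-3-en-2-ol
Conditions: CAL-B (Novozym 435), vinyl laurate (0.6 equiv), pentane, rt, run just past half conversion; filter, distil
Reagents that add atoms: none
Why: In this lipase-catalysed kinetic resolution CAL-B acylates the R alcohol according to the Kazlauskas rule (propenyl large, methyl medium), so going slightly beyond half conversion should leave 9 in high enantiomeric purity, and the heavy laurate lets the volatile alcohol be distilled off.

**Step 4**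
Reactants: 7 3-[3,4-bis(benzyloxy)-5-methoxyphenyl]propanoic acid; 9 (S,E)-pent-3-en-2-ol
Product: 10 (S,E)-pent-3-en-2-yl 3-[3,4-bis(benzyloxy)-5-methoxyphenyl]propanoate
Conditions: DCC, DMAP (10 mol%), CH2Cl2, 0 °C → rt
Reagents that add atoms: none
Why: In the Steglich esterification only the O–H bond of 9 reacts, so the carbinol configuration and the E-alkene are carried over unchanged.

**Step 5**
Reactants: 10 (S,E)-pent-3-en-2-yl 3-[3,4-bis(benzyloxy)-5-methoxyphenyl]propanoate
Product: 14 (2R,3R,4E)-2-[3,4-bis(benzyloxy)-5-methoxybenzyl]-3-methylhex-4-enoic acid, via lithium enolate 11 (not isolated), via E-silyl ketene acetal 12 (not isolated), via trimethylsilyl ester 13 (not isolated)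
Conditions: i-Pr2NH, n-BuLi, THF, 0 °C (→ LDA, 1.15 equiv); 10, −78 °C; TMSCl–Et3N, −78 °C → rt, then 50 °C; 1 M HCl
Reagents that add atoms: lithium diisopropylamide, [Li+].CC(C)[N-]C(C)C (Li, held by 11 only); chlorotrimethylsilane, C[Si](C)(C)Cl (Me3Si, held by 12 and 13 only); no reagent atom other than H remains in 14
Why: Ireland–Claisen rearrangement: LDA in THF free of polar cosolvent deprotonates 10 through the closed lithium-bridged transition state, which places the arylmethyl group trans to OLi, and O-silylation fixes this as the E-silyl ketene acetal 12. On warming, 12 undergoes a concerted suprafacial [3,3] shift through a chair in which the carbinol C–O bond breaks while the C2–C3 (lignan C8–C8') bond forms; only a six-atom cyclic transition state is passed and no ring is closed. C3 (C8') is set by 1,3-chirality transfer: with the carbinol methyl pseudo-equatorial, the S centre offers one face of the E-alkene, which gives 3R and a new E double bond while the original stereocentre is consumed. C2 (C8) is set relative to C3 by pairing the E-ketene acetal (arylmethyl cis to the allylic oxygen, hence axial-like) with the E-alkene (methyl equatorial), which gives the anti acid, 2R,3R, the relative configuration that becomes the C2 and not the meso series. The closest known case is the rearrangement of propanoates of enantioenriched secondary E-allylic alcohols, from which 10 differs only by a remote aryl group. The step needs one enolate geometry, one alkene geometry and one chair, secured by cosolvent-free enolisation, by E-alcohol 9 and by the equatorial preference of the carbinol methyl, and any syn acid should be removable by crystallisation or chromatography of 14.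

**Step 6**
Reactants: 14 (2R,3R,4E)-2-[3,4-bis(benzyloxy)-5-methoxybenzyl]-3-methylhex-4-enoic acid
Product: 15 (2R,3R,4E)-2-[3,4-bis(benzyloxy)-5-methoxybenzyl]-3-methylhex-4-en-1-ol
Conditions: LiAlH4, THF, 0 °C → rt; Fieser work-up
Reagents that add atoms: none
Why: LiAlH4 reduces the carboxylic acid to the primary alcohol, the carboxylate formed first resists α-deprotonation so C2 is safe, and the isolated alkene and the aryl ethers are inert.

**Step 7**
Reactants: 15 (2R,3R,4E)-2-[3,4-bis(benzyloxy)-5-methoxybenzyl]-3-methylhex-4-en-1-ol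
Product: 16 (2R,3R,4E)-2-[3,4-bis(benzyloxy)-5-methoxybenzyl]-3-methylhex-4-en-1-yl 4-methylbenzenesulfonate
Conditions: TsCl, Et3N, DMAP (cat.), CH2Cl2, 0 °C → rt
Reagents that add atoms: p-toluenesulfonyl chloride, Cc1ccc(cc1)S(=O)(=O)Cl
Why: Routine O-sulfonylation of the only free hydroxyl group breaks no bond to a stereocentre.

**Step 8**
Reactants: 16 (2R,3R,4E)-2-[3,4-bis(benzyloxy)-5-methoxybenzyl]-3-methylhex-4-en-1-yl 4-methylbenzenesulfonate
Product: 17 1,2-bis(benzyloxy)-5-[(2R,3S,4E)-2,3-dimethylhex-4-en-1-yl]-3-methoxybenzene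
Conditions: LiEt3BH (3 equiv), THF, 0 °C → rt
Reagents that add atoms: none
Why: SN2 hydride displacement of the primary tosylate by lithium triethylborohydride, the standard reagent for β-branched sulfonates, turns C9 into methyl; the allylic centre changes descriptor from R to S only because the CIP ranking changes.

**Step 9**
Reactants: 17 1,2-bis(benzyloxy)-5-[(2R,3S,4E)-2,3-dimethylhex-4-en-1-yl]-3-methoxybenzene
Product: 19 (2S,3R)-4-[3,4-bis(benzyloxy)-5-methoxyphenyl]-2,3-dimethylbutanal, via vicinal diol 18 (not isolated)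
Conditions: OsO4 (2 mol%), NaIO4 (4 equiv), 2,6-lutidine, dioxane–H2O 3:1, rt; used at once
Reagents that add atoms: osmium tetroxide, O=[Os](=O)(=O)=O; sodium periodate, [Na+].[O-]I(=O)(=O)=O
Why: Lemieux–Johnson cleavage (syn-dihydroxylation, then periodate glycol fission) is preferred to ozone because the trialkoxyarenes are inert to it, and the lutidine buffer keeps the medium near neutral so the α-centre C8' of the aldehyde should not epimerise.

**Step 10**
Reactants: 20 5-bromo-2-hydroxy-3-methoxybenzaldehyde
Product: 22 5-bromo-3-methoxybenzene-1,2-diol, via aryl formate 21 (not isolated)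
Conditions: 30% H2O2, aq. NaOH, 0 °C → rt, N2; then HCl
Reagents that add atoms: hydrogen peroxide, OO
Why: In the Dakin oxidation the ortho-hydroxyaryl group migrates from the peroxide adduct to oxygen and the formate is hydrolysed in the same basic medium, which places bromine para to the central oxygen as ring B requires.

**Step 11**
Reactants: 22 5-bromo-3-methoxybenzene-1,2-diol
Product: 23 1,2-bis(benzyloxy)-5-bromo-3-methoxybenzene
Conditions: BnBr (2.4 equiv), K2CO3, DMF, 60 °C, N2
Reagents that add atoms: benzyl bromide, BrCc1ccccc1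
Why: Williamson etherification of the catechol gives ring B the same protecting groups as ring A so that all leave together at the end.

**Step 12**
Reactants: 23 1,2-bis(benzyloxy)-5-bromo-3-methoxybenzene; 19 (2S,3R)-4-[3,4-bis(benzyloxy)-5-methoxyphenyl]-2,3-dimethylbutanal
Product: 25 (2S,3R)-1,4-bis[3,4-bis(benzyloxy)-5-methoxyphenyl]-2,3-dimethylbutan-1-ol (both C1 epimers), via arylmagnesium bromide 24 (not isolated)
Conditions: 23, Mg, I2 (cat.), THF, reflux; then 19, THF, −78 → −20 °C; sat. aq. NH4Cl
Reagents that add atoms: magnesium, [Mg] (held by 24 only; no reagent atom other than H remains in 25)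
Why: Grignard addition of an aryl nucleophile to the aldehyde forms the C1'–C7' bond quickly at low temperature, and the new C7' carbinol centre needs no control because it is removed in the next step.

**Step 13**
Reactants: 25 (2S,3R)-1,4-bis[3,4-bis(benzyloxy)-5-methoxyphenyl]-2,3-dimethylbutan-1-ol
Product: 26 sauriol A, 5,5'-[(2R,3R)-2,3-dimethylbutane-1,4-diyl]bis(3-methoxybenzene-1,2-diol)
Conditions: H2 (4 bar), 20% Pd(OH)2/C, EtOH–AcOH 9:1, rt → 40 °C; work-up under Ar
Reagents that add atoms: none
Why: Catalytic hydrogenolysis cleaves the four aryl benzyl ethers and the electron-rich secondary benzylic C7'–OH bond on palladium in weakly acidic medium, a combination established for 7-hydroxy dibenzylbutane lignans, while the non-benzylic centres C8 and C8' are untouched and loss of the hydroxyl restores C2 symmetry.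

**Compound list**
1 | 5-hydroxyvanillin | COc1cc(C=O)cc(O)c1O | starting material
2 | 3,4-bis(benzyloxy)-5-methoxybenzaldehyde | COc1cc(C=O)cc(OCc2ccccc2)c1OCc1ccccc1 | intermediate
3 | Meldrum's acid | CC1(C)OC(=O)CC(=O)O1 | starting material
4 | 5-[3,4-bis(benzyloxy)-5-methoxybenzylidene]-2,2-dimethyl-1,3-dioxane-4,6-dione | COc1cc(C=C2C(=O)OC(C)(C)OC2=O)cc(OCc2ccccc2)c1OCc1ccccc1 | intermediate
5 | 5-[3,4-bis(benzyloxy)-5-methoxybenzyl]-2,2-dimethyl-1,3-dioxane-4,6-dione | COc1cc(CC2C(=O)OC(C)(C)OC2=O)cc(OCc2ccccc2)c1OCc1ccccc1 | intermediate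
6 | 2-[3,4-bis(benzyloxy)-5-methoxybenzyl]malonic acid | COc1cc(CC(C(=O)O)C(=O)O)cc(OCc2ccccc2)c1OCc1ccccc1 | intermediate
7 | 3-[3,4-bis(benzyloxy)-5-methoxyphenyl]propanoic acid | COc1cc(CCC(=O)O)cc(OCc2ccccc2)c1OCc1ccccc1 | intermediate
8 | rac-(E)-pent-3-en-2-ol | C/C=C/C(C)O | starting material
9 | (S,E)-pent-3-en-2-ol | C/C=C/[C@H](C)O | intermediate
10 | (S,E)-pent-3-en-2-yl 3-[3,4-bis(benzyloxy)-5-methoxyphenyl]propanoate | COc1cc(CCC(=O)O[C@@H](C)/C=C/C)cc(OCc2ccccc2)c1OCc1ccccc1 | intermediate
11 | lithium enolate of 10, arylmethyl trans to OLi (Z by CIP, E(O) in enolate usage) | COc1cc(C/C=C(/O[Li])O[C@@H](C)/C=C/C)cc(OCc2ccccc2)c1OCc1ccccc1 | intermediate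
12 | (E)-trimethylsilyl ketene acetal of 10, arylmethyl trans to OSiMe3 | COc1cc(C/C=C(/O[Si](C)(C)C)O[C@@H](C)/C=C/C)cc(OCc2ccccc2)c1OCc1ccccc1 | intermediate
13 | trimethylsilyl (2R,3R,4E)-2-[3,4-bis(benzyloxy)-5-methoxybenzyl]-3-methylhex-4-enoate | COc1cc(C[C@@H](C(=O)O[Si](C)(C)C)[C@H](C)/C=C/C)cc(OCc2ccccc2)c1OCc1ccccc1 | intermediate
14 | (2R,3R,4E)-2-[3,4-bis(benzyloxy)-5-methoxybenzyl]-3-methylhex-4-enoic acid | COc1cc(C[C@@H](C(=O)O)[C@H](C)/C=C/C)cc(OCc2ccccc2)c1OCc1ccccc1 | intermediate
15 | (2R,3R,4E)-2-[3,4-bis(benzyloxy)-5-methoxybenzyl]-3-methylhex-4-en-1-ol | COc1cc(C[C@@H](CO)[C@H](C)/C=C/C)cc(OCc2ccccc2)c1OCc1ccccc1 | intermediate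
16 | (2R,3R,4E)-2-[3,4-bis(benzyloxy)-5-methoxybenzyl]-3-methylhex-4-en-1-yl 4-methylbenzenesulfonate | COc1cc(C[C@@H](COS(=O)(=O)c2ccc(C)cc2)[C@H](C)/C=C/C)cc(OCc2ccccc2)c1OCc1ccccc1 | intermediate
17 | 1,2-bis(benzyloxy)-5-[(2R,3S,4E)-2,3-dimethylhex-4-en-1-yl]-3-methoxybenzene | COc1cc(C[C@@H](C)[C@H](C)/C=C/C)cc(OCc2ccccc2)c1OCc1ccccc1 | intermediate
18 | (4S,5R)-6-[3,4-bis(benzyloxy)-5-methoxyphenyl]-4,5-dimethylhexane-2,3-diol (syn-addition diol, both facial isomers) | COc1cc(C[C@@H](C)[C@H](C)C(O)C(C)O)cc(OCc2ccccc2)c1OCc1ccccc1 | intermediate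
19 | (2S,3R)-4-[3,4-bis(benzyloxy)-5-methoxyphenyl]-2,3-dimethylbutanal | COc1cc(C[C@@H](C)[C@H](C)C=O)cc(OCc2ccccc2)c1OCc1ccccc1 | intermediate
20 | 5-bromo-2-hydroxy-3-methoxybenzaldehyde | COc1cc(Br)cc(C=O)c1O | starting material
21 | 5-bromo-2-hydroxy-3-methoxyphenyl formate | COc1cc(Br)cc(OC=O)c1O | intermediate
22 | 5-bromo-3-methoxybenzene-1,2-diol | COc1cc(Br)cc(O)c1O | intermediate
23 | 1,2-bis(benzyloxy)-5-bromo-3-methoxybenzene | COc1cc(Br)cc(OCc2ccccc2)c1OCc1ccccc1 | intermediate
24 | [3,4-bis(benzyloxy)-5-methoxyphenyl]magnesium bromide | COc1cc([Mg]Br)cc(OCc2ccccc2)c1OCc1ccccc1 | intermediate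
25 | (2S,3R)-1,4-bis[3,4-bis(benzyloxy)-5-methoxyphenyl]-2,3-dimethylbutan-1-ol (C1 epimers) | COc1cc(C[C@@H](C)[C@H](C)C(O)c2cc(OC)c(OCc3ccccc3)c(OCc3ccccc3)c2)cc(OCc2ccccc2)c1OCc1ccccc1 | intermediate
26 | sauriol A, (8R,8'R) | COc1cc(C[C@@H](C)[C@H](C)Cc2cc(O)c(O)c(OC)c2)cc(O)c1O | target

**Step count**
Total steps: 13. Longest linear sequence: 10 (steps 1, 2, 4, 5, 6, 7, 8, 9, 12, 13).

**Steps most likely to fail**

Step 5.
- Risk: incomplete control of enolate geometry would leak material into the syn acid and so into the meso series. Partial passage through the chair with an axial carbinol methyl would give a Z-alkene with mirror-image new centres, which lowers the enantiomeric purity once the alkene is cleaved.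
- Fallback: keep the same [3,3] bond formation but invert both geometries. The route sets out from 7 and comes back at 13.
- Route: commercial pent-3-yn-2-one is reduced by Noyori asymmetric transfer hydrogenation with the (R,R)-TsDPEN–Ru(p-cymene) catalyst in i-PrOH to (R)-pent-3-yn-2-ol F1. Lindlar semihydrogenation gives (R,Z)-pent-3-en-2-ol F2, and Steglich coupling with 7 gives the (R,Z)-pent-3-en-2-yl ester F3. Enolisation with LDA in THF–DMPU gives the lithium enolate with arylmethyl cis to OLi F4, and TMSCl converts it into the (Z)-silyl ketene acetal F5.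
- Outcome: in the chair of F5, allylic 1,3-strain of the Z-alkene forbids an axial carbinol methyl. The Z/Z pairing again gives the anti relationship, and the R carbinol gives 2R,3R with an E-alkene, that is silyl ester 13 and then 14.

Step 12.
- Risk: the aryl-metal may enolise the α-branched aldehyde, and the aldehyde may epimerise at C8' during handling. Either cuts conversion or stereochemical integrity.
- Fallback: replace carbonyl addition by an sp3–sp2 cross-coupling. The route sets out from 19 and comes back at 26.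
- Route: the crude aldehyde is reduced at once with NaBH4 in MeOH to (2S,3R)-4-[3,4-bis(benzyloxy)-5-methoxyphenyl]-2,3-dimethylbutan-1-ol F6. This is converted with I2, PPh3 and imidazole into the primary iodide F7. Iron-catalysed Kumada-type alkyl–aryl coupling [Fe(acac)3, TMEDA, THF, 0 °C] with Grignard reagent 24 gives tetra-O-benzyl sauriol A F8. Plain hydrogenolysis (H2, Pd/C, EtOAc–EtOH) then gives 26, with no benzylic alcohol to remove.

Step 13.
- Risk: the C7'–OH bond may stay behind once the phenols are unmasked. Alternatively, acid may ionise C7', and the other arene would then attack it to close an aryltetralin.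
- Fallback: separate the two tasks and remove the hydroxyl by a radical path. The route sets out from 25 and comes back at 26.
- Route: 25 is acylated with phenyl chlorothionoformate (pyridine, DMAP, CH2Cl2) to the O-phenyl thionocarbonate F9. Barton–McCombie deoxygenation (Bu3SnH, AIBN, toluene, 80 °C) gives the tetrabenzyl ether F8 described above. Neutral hydrogenolysis (H2, Pd/C) then gives 26.

**Further compounds**
F1 | step 5 | (R)-pent-3-yn-2-ol | O[C@H](C)C#CC
F2 | step 5 | (R,Z)-pent-3-en-2-ol | O[C@H](C)/C=C\C
F3 | step 5 | (R,Z)-pent-3-en-2-yl 3-[3,4-bis(benzyloxy)-5-methoxyphenyl]propanoate | COc1cc(CCC(=O)O[C@H](C)/C=C\C)cc(OCc2ccccc2)c1OCc1ccccc1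
F4 | step 5 | lithium enolate of F3, arylmethyl cis to OLi | COc1cc(C/C=C(\O[Li])O[C@H](C)/C=C\C)cc(OCc2ccccc2)c1OCc1ccccc1
F5 | step 5 | (Z)-trimethylsilyl ketene acetal of F3 | COc1cc(C/C=C(\O[Si](C)(C)C)O[C@H](C)/C=C\C)cc(OCc2ccccc2)c1OCc1ccccc1
F6 | step 12 | (2S,3R)-4-[3,4-bis(benzyloxy)-5-methoxyphenyl]-2,3-dimethylbutan-1-ol | COc1cc(C[C@@H](C)[C@H](C)CO)cc(OCc2ccccc2)c1OCc1ccccc1
F7 | step 12 | 1,2-bis(benzyloxy)-5-[(2R,3S)-4-iodo-2,3-dimethylbutyl]-3-methoxybenzene | COc1cc(C[C@@H](C)[C@H](C)CI)cc(OCc2ccccc2)c1OCc1ccccc1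
F8 | step 12 | (2R,3R)-1,4-bis[3,4-bis(benzyloxy)-5-methoxyphenyl]-2,3-dimethylbutane | COc1cc(C[C@@H](C)[C@H](C)Cc2cc(OC)c(OCc3ccccc3)c(OCc3ccccc3)c2)cc(OCc2ccccc2)c1OCc1ccccc1
F9 | step 13 | O-{(2S,3R)-1,4-bis[3,4-bis(benzyloxy)-5-methoxyphenyl]-2,3-dimethylbutyl} O-phenyl thionocarbonate | COc1cc(C[C@@H](C)[C@H](C)C(OC(=S)Oc2ccccc2)c2cc(OC)c(OCc3ccccc3)c(OCc3ccccc3)c2)cc(OCc2ccccc2)c1OCc1ccccc1
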